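The readings were generated by integration for substances that don't exist; scatter was added.

At early times the alder flask moves fast: it shows 26 % mono adduct at 0.250 h, and the last reading of the cedar run is 24 % at 50.0 min.

| flask | substrate | reagent | temperature | remark | time |
|---|---|---|---|---|---|
| alder | 0.40 M | 1.5 equiv | 70 °C | the very flask that is asked about, followed so far |  |
| cedar | 0.20 M | 1.5 equiv | 65 °C | run made earlier |  |
| flask | 0.40 M | 1.50 equiv | 70 °C |  | 4.0 h |

- alder (time / h: mono adduct / %): 0.250: 26; 0.667: 27; 1.33: 30; 3.00: 34
- cedar (time / min: mono adduct / %): 4.00: 6; 8.00: 6; 20.0: 20; 50.0: 24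

(scatter of a reading: 2 percentage points)

- Friday's: at 4.0 h raise the temperature by 15 K, then wait 4.0 h
- Tuesday's: at 4.0 h take out 90 % of the mono adduct then present, then wait 4.0 h
- Sunday's: at 4.0 h add reagent, 100 % of the amount charged, then wait 4.0 h
- Saturday's: change nothing and wait 4.0 h more

1. mono adduct, in percent of the substrate first charged, at 4.0 h
2. what to do for the largest gain in mono adduct; "none" if nothing gains more than 2 percentage points (Friday's / Tuesday's / Sunday's / Saturday's / none)
3. mono adduct present, with what was taken out counted in, in percent of the substrate first charged, after Friday's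
4. mono adduct present, with what was taken out counted in, in percent of the substrate first charged, after Saturday's

- mono adduct taken out counts as made
- additions bring no volume worth counting

Does the alder flask still move after this burst? Its readings rise by 8 percentage points over 2.75 h. At that pace it would need 8.94 h to make its burst share once more; we call this span the creep time, a characteristic time. It is a reading, and each point scatters by 2 points.

So how far can a straight line be trusted? The creep time is far longer than the 0.250 h of the first reading, so we read burst and creep as separate regimes. The step of 1.00 h past the last reading then gives us 36.9 % at 4.0 h.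

Does waiting pay? Saturday's 4.0 h is half the creep time, so our line adds 12 points and reaches 48.5 %.

The forecast gives 37 % (34.5 % to 39 %), and for Saturday's 46 % (42 % to 50 %), lower than the 48.5 % of our line. For Friday's it gives 60 % (50 % to 72 %), and it chooses Friday's: “Friday's looks best, with moderate confidence.”

The flask gives 35.0 % at 4.0 h, 54.0 % after Friday's and 38.5 % after Saturday's; the best choice is Friday's, with a gain of 19 points.

    substrate + reagent → mono adduct (k = 0.0660 L mol⁻¹ min⁻¹, Ea = 64.0 kJ mol⁻¹)
    substrate ⇌ dormant form (K = 14.0, k = 0.0160 min⁻¹, Ea = 107 kJ mol⁻¹, ΔH = −15.0 kJ mol⁻¹)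
    reagent + mono adduct ⇌ bis adduct (K = 4.10 L mol⁻¹, k = 0.120 L mol⁻¹ min⁻¹, Ea = 64.0 kJ mol⁻¹, ΔH = −34.0 kJ mol⁻¹)
    (constants at 70 °C)

The flask has not come to rest at 4.0 h. Left for 40.0 h, it holds 56.4 % mono adduct against 35.0 %, while the dormant form goes from 33.1 % to 12.6 % and the bis adduct from 30.7 % to 30.4 %. Over that later span, the same measure gives a creep time of 43.6 h, longer than the 8.94 h read from the early span.

If the creep pace follows the reagent charged, a neighbour flask with 0.380 equiv has a creep time of 35.3 h, far longer than 4.0 h, so we expect little creep there by 4.0 h. That neighbour flask gives 23.2 % at 4.0 h.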